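**Retrosynthetic overview**
1. Target 30 ⇐ its 8-O-TBS ether 29 ⇐ bromo-aldehyde 27 by intramolecular Nozaki–Hiyama (CrCl2) allylation: the C6–C7 bond closes the ten-membered carbocycle first, then the C6 alkoxide closes the α-methylene-γ-lactone in the same step.
2. 27 ⇐ carbinol 22 ⇐ aldehyde 11 (C2–C6, C15) + (Z)-vinyl iodide 21 (C1, C7–C14) by asymmetric Ni/Cr coupling (C1–C2 bond, C2 stereocentre); the angelate goes on before ring closure.
3. 11 ⇐ 3,3-diethoxypropyne + ethylene oxide; an OH-directed trans-hydrostannation fixes the C4=C5 geometry and provides the handle for C15.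
4. 21 ⇐ (R)-PMB glycidyl ether (C8 stereocentre): acetylide opening, Negishi anti-carboalumination/iodination (Z-C1=C10), Baylis–Hillman with methyl acrylate (C11–C13).

Assumption: atom labels C1–C15 are germacrane numbers (C6 = lactone O–CH, C7 = ring-fusion CH, C8 = CHOH, C2 = CH–O-angelate, C15 = CH2OAc), and epoxide 12 is bought (it is the PMB ether of (S)-glycidol).

**Fragment A (aldehyde 11)**

Step 1
Reactants: 1 3,3-diethoxyprop-1-yne; 2 ethylene oxide
Product: 4 5,5-diethoxypent-3-yn-1-ol, via lithium acetylide 3 (not isolated)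
Conditions: n-BuLi, THF, −78 °C; then 2, DMSO, 0 °C → rt; H2O
Reagents that add atoms: none
Why: Acetylide alkylation by SN2 opening of the epoxide (hydroxyethylation) gives the C2–C6 chain with the aldehyde carbon C6 masked as an acetal; no stereocentre is formed.

Step 2
Reactants: 4 5,5-diethoxypent-3-yn-1-ol
Product: 5 (3Z)-5,5-diethoxy-3-(tributylstannyl)pent-3-en-1-ol
Conditions: [Cp*RuCl]4 (1.25 mol %), Bu3SnH, CH2Cl2, rt
Reagents that add atoms: tributyltin hydride, CCCC[SnH](CCCC)CCCC
Why: Hydroxyl-directed Ru-catalysed trans-hydrostannation: the OH···Cl–Ru hydrogen bond steers tin to the alkyne carbon nearer the OH and H adds anti, so tin (the future C15 site) ends up cis to the acetal carbon, which fixes the C4=C5 geometry.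

Step 3
Reactants: 5 (3Z)-5,5-diethoxy-3-(tributylstannyl)pent-3-en-1-ol
Product: 6 TBS ether of 5
Conditions: TBSCl, imidazole, DMF, rt
Reagents that add atoms: tert-butyldimethylsilyl chloride, CC(C)(C)[Si](C)(C)Cl
Why: Silylation masks the primary alcohol (future C2 aldehyde) so that only the C15 hydroxyl made next is acetylated.

Step 4
Reactants: 6 TBS ether of 5
Product: 8 (2Z)-2-[2-(tert-butyldimethylsilyloxy)ethyl]-4,4-diethoxybut-2-en-1-ol, via vinyllithium 7 (not isolated)
Conditions: n-BuLi, THF, −78 → −40 °C; (CH2O)n, −40 °C → rt; H2O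
Reagents that add atoms: formaldehyde (from paraformaldehyde), C=O
Why: Tin–lithium exchange and hydroxymethylation of the vinyllithium both proceed with retention of alkene geometry, so CH2OH (C15) is cis to the acetal carbon C6.

Step 5
Reactants: 8 (2Z)-2-[2-(tert-butyldimethylsilyloxy)ethyl]-4,4-diethoxybut-2-en-1-ol
Product: 9 (2Z)-2-[2-(tert-butyldimethylsilyloxy)ethyl]-4,4-diethoxybut-2-en-1-yl acetate
Conditions: Ac2O, Et3N, DMAP (cat.), CH2Cl2, 0 °C
Reagents that add atoms: acetic anhydride, CC(=O)OC(C)=O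
Why: DMAP-catalysed acetylation installs the C15 acetate of the target on the only free hydroxyl.

Step 6
Reactants: 9 (2Z)-2-[2-(tert-butyldimethylsilyloxy)ethyl]-4,4-diethoxybut-2-en-1-yl acetate
Product: 10 (2Z)-4,4-diethoxy-2-(2-hydroxyethyl)but-2-en-1-yl acetate
Conditions: TBAF, AcOH, THF, 0 °C → rt
Reagents that add atoms: none
Why: Buffered fluoride desilylation frees the primary alcohol while the acetal (acid-labile) and the acetate (base-labile) survive.

Step 7
Reactants: 10 (2Z)-4,4-diethoxy-2-(2-hydroxyethyl)but-2-en-1-yl acetate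
Product: 11 (2Z)-4,4-diethoxy-2-(2-oxoethyl)but-2-en-1-yl acetate
Conditions: Dess–Martin periodinane, pyridine, CH2Cl2, 0 °C; used crude at once
Reagents that add atoms: none
Why: Buffered Dess–Martin oxidation gives the β,γ-unsaturated aldehyde under non-basic conditions that do not move the double bond into conjugation.

**Fragment B (vinyl iodide 21)**

Step 8
Reactants: 12 (2R)-2-{[(4-methoxybenzyl)oxy]methyl}oxirane
Product: 13 (2R)-1-[(4-methoxybenzyl)oxy]pent-4-yn-2-ol
Conditions: HC≡CLi·H2NCH2CH2NH2, DMSO, rt; H2O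
Reagents that add atoms: lithium acetylide–ethylenediamine complex, [Li]C#C.NCCN
Why: SN2 opening of the terminal epoxide at CH2 by acetylide leaves the stereocentre of 12 untouched; it becomes C8 of the target.

Step 9
Reactants: 13 (2R)-1-[(4-methoxybenzyl)oxy]pent-4-yn-2-ol
Product: 15 (2R,4Z)-5-iodo-1-[(4-methoxybenzyl)oxy]-4-methylpent-4-en-2-ol, via (Z)-alkenylalane chelate 14 (not isolated)
Conditions: Me3Al (4 equiv), Cp2ZrCl2 (0.3 equiv), (CH2Cl)2, rt then 60 °C, 48 h; I2, THF, −30 °C; aqueous work-up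
Reagents that add atoms: trimethylaluminium, C[Al](C)C; iodine, II
Why: Negishi Zr-catalysed methylalumination of the homopropargylic alkoxide followed by chelation-controlled isomerisation (net anti-carbometalation) and iodinolysis with retention gives the vinyl iodide with I cis to the CH2 chain, i.e. the Z-C1=C10 geometry with the C14 methyl in place.

Step 10
Reactants: 15 (2R,4Z)-5-iodo-1-[(4-methoxybenzyl)oxy]-4-methylpent-4-en-2-ol
Product: 16 TBS ether of 15
Conditions: TBSCl, imidazole, DMF, rt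
Reagents that add atoms: tert-butyldimethylsilyl chloride, CC(C)(C)[Si](C)(C)Cl
Why: Silylation protects the C8 hydroxyl until the last step, which keeps it from attacking the later allylic bromide or the lactone carbonyl.

Step 11
Reactants: 16 TBS ether of 15
Product: 17 (2R,4Z)-2-[(tert-butyldimethylsilyl)oxy]-5-iodo-4-methylpent-4-en-1-ol
Conditions: DDQ, CH2Cl2–pH 7 buffer, 0 °C
Reagents that add atoms: none
Why: Oxidative PMB cleavage is selective for the electron-rich benzyl ether and leaves the vinyl iodide and TBS ether alone.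

Step 12
Reactants: 17 (2R,4Z)-2-[(tert-butyldimethylsilyl)oxy]-5-iodo-4-methylpent-4-en-1-ol
Product: 18 (2R,4Z)-2-[(tert-butyldimethylsilyl)oxy]-5-iodo-4-methylpent-4-enal
Conditions: Dess–Martin periodinane, pyridine, CH2Cl2, 0 °C
Reagents that add atoms: none
Why: Dess–Martin oxidation gives the α-silyloxy aldehyde without epimerising the adjacent stereocentre.

Step 13
Reactants: 18 (2R,4Z)-2-[(tert-butyldimethylsilyl)oxy]-5-iodo-4-methylpent-4-enal; 19 methyl acrylate
Product: 20 methyl (4R,6Z)-4-[(tert-butyldimethylsilyl)oxy]-3-hydroxy-7-iodo-6-methyl-2-methylidenehept-6-enoate (C3 epimer mixture)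
Conditions: 19 (5 equiv, neat), DABCO (1 equiv), MeOH (cat.), rt, 3–5 d
Reagents that add atoms: none
Why: Morita–Baylis–Hillman reaction attaches the C11–C13 acrylate unit to the activated α-oxy aldehyde; the new carbinol centre (C7) forms unselectively, which does not matter because it becomes sp2 in step 18 and is reset in step 19.

Step 14
Reactants: 20 methyl (4R,6Z)-4-[(tert-butyldimethylsilyl)oxy]-3-hydroxy-7-iodo-6-methyl-2-methylidenehept-6-enoate
Product: 21 TES ether of 20 (C3 epimer mixture)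
Conditions: TESOTf, 2,6-lutidine, CH2Cl2, −78 °C
Reagents that add atoms: triethylsilyl triflate, CC[Si](CC)(CC)OS(=O)(=O)C(F)(F)F
Why: Silylation masks the Baylis–Hillman hydroxyl so that only the C2 hydroxyl formed in step 15 is esterified; TES is chosen because it comes off later with the acetal while the TBS ether stays.

**Union and endgame**

Step 15
Reactants: 11 (2Z)-4,4-diethoxy-2-(2-oxoethyl)but-2-en-1-yl acetate; 21 TES ether of 20
Product: 22 methyl (4R,6Z,8S,10Z)-10-(acetoxymethyl)-4-[(tert-butyldimethylsilyl)oxy]-12,12-diethoxy-8-hydroxy-6-methyl-2-methylidene-3-[(triethylsilyl)oxy]dodeca-6,10-dienoate (C3 epimer mixture)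
Conditions: CrCl2 (4 equiv), Kishi oxazoline–sulfonamide ligand (4.4 equiv), Et3N (4.4 equiv), THF, rt; then NiCl2 (0.1 equiv), 11 and 21, rt
Reagents that add atoms: none
Why: Asymmetric Nozaki–Hiyama–Kishi coupling: the alkenyl–Cr(III) species adds 1,2 to the aldehyde with retention of the Z geometry and tolerates the acetal, esters and enolisable aldehyde; the new C2 centre is set by the chiral Cr complex of N-{2-[(4S)-4-isopropyl-4,5-dihydrooxazol-2-yl]-6-methylphenyl}methanesulfonamide or its antipode (reagent control; I cannot state from memory which antipode gives 2S, so it is chosen on a pilot run with Mosher analysis), and the minor 2R epimer is a separable diastereomer.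

Step 16
Reactants: 22 C2 carbinol from step 15; 23 angelic acid
Product: 25 angelate ester of 22, via mixed anhydride 24 (not isolated)
Conditions: 23, 2,4,6-Cl3C6H2COCl, Et3N, toluene, rt; then 22, 75 °C
Reagents that add atoms: none
Why: Yamaguchi-type esterification through the angelic/trichlorobenzoic mixed anhydride without DMAP acylates the allylic alcohol with retention at C2 and without angelate-to-tiglate isomerisation.

Step 17
Reactants: 25 angelate ester of 22
Product: 26 methyl (4R,6Z,8S,10Z)-10-(acetoxymethyl)-4-[(tert-butyldimethylsilyl)oxy]-3-hydroxy-6-methyl-2-methylidene-8-{[(2Z)-2-methylbut-2-enoyl]oxy}-12-oxododeca-6,10-dienoate (C3 epimer mixture)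
Conditions: AcOH–THF–H2O (3:1:1), rt
Reagents that add atoms: water, O
Why: Mild acid hydrolysis unmasks the enal from its acetal and cleaves the TES ether in one operation, while the hindered secondary TBS ether and the three esters survive.

Step 18
Reactants: 26 hydroxy enal from step 17
Product: 27 methyl (2Z,4R,6Z,8S,10Z)-10-(acetoxymethyl)-2-(bromomethyl)-4-[(tert-butyldimethylsilyl)oxy]-6-methyl-8-{[(2Z)-2-methylbut-2-enoyl]oxy}-12-oxododeca-2,6,10-trienoate
Conditions: NBS, Me2S, CH2Cl2, −20 → 0 °C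
Reagents that add atoms: N-bromosuccinimide, O=C1CCC(=O)N1Br
Why: Corey–Kim-type activation of the Baylis–Hillman alcohol and SN2′ attack of bromide give the thermodynamically favoured (Z)-2-(bromomethyl)enoate and erase the C7 carbinol centre; the aldehyde, esters and silyl ether are inert.

Step 19
Reactants: 27 bromo-aldehyde from step 18
Product: 29 8-O-TBS ether of the target, via hydroxy ester 28 (not isolated)
Conditions: CrCl2 (10 equiv), THF, 2 mM (slow addition), rt; then p-TsOH (cat.), CH2Cl2, rt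
Reagents that add atoms: none
Why: Intramolecular Nozaki–Hiyama (Barbier-type) allylation: the allyl–Cr(III) adds through its γ-carbon C7 to the enal in a chair-like transition state inside the forming ten-membered ring with the C5 and C8 arms pseudo-equatorial (anti adduct, hence the 6,7-trans lactone once the C6–OH closes onto the methyl ester), and with C8–H in the plane of the allyl unit (A1,3 strain) and the C9 tether anti to the forming bond, which is expected, not assured, to give 6R,7S.

Step 20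
Reactants: 29 8-O-TBS ether of the target
Product: 30 target, [(3aR,4R,6Z,8S,10Z,11aR)-4-hydroxy-6-methyl-3-methylidene-8-{[(2Z)-2-methylbut-2-enoyl]oxy}-2-oxo-2,3,3a,4,5,8,9,11a-octahydrocyclodeca[b]furan-10-yl]methyl acetate
Conditions: HF·pyridine, pyridine, THF, 0 °C → rt
Reagents that add atoms: none
Why: Buffered acidic fluoride desilylation frees the C8 hydroxyl without touching the acetate, the angelate or the α-methylene lactone and without base that could trigger translactonisation.

**Compound list**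
1 | 3,3-diethoxyprop-1-yne | C#CC(OCC)OCC | starting material
2 | ethylene oxide (oxirane) | C1CO1 | starting material
3 | lithium 3,3-diethoxyprop-1-yn-1-ide (not isolated) | [Li]C#CC(OCC)OCC | intermediate
4 | 5,5-diethoxypent-3-yn-1-ol | OCCC#CC(OCC)OCC | intermediate
5 | (3Z)-5,5-diethoxy-3-(tributylstannyl)pent-3-en-1-ol (Sn cis to the acetal carbon) | OCC/C(=C/C(OCC)OCC)[Sn](CCCC)(CCCC)CCCC | intermediate
6 | tert-butyl{[(3Z)-5,5-diethoxy-3-(tributylstannyl)pent-3-en-1-yl]oxy}dimethylsilane | CC(C)(C)[Si](C)(C)OCC/C(=C/C(OCC)OCC)[Sn](CCCC)(CCCC)CCCC | intermediate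
7 | vinyllithium from 6, Li in place of Bu3Sn and cis to the acetal carbon (not isolated) | CC(C)(C)[Si](C)(C)OCC/C([Li])=C/C(OCC)OCC | intermediate
8 | (2Z)-2-[2-(tert-butyldimethylsilyloxy)ethyl]-4,4-diethoxybut-2-en-1-ol | CC(C)(C)[Si](C)(C)OCC/C(CO)=C/C(OCC)OCC | intermediate
9 | (2Z)-2-[2-(tert-butyldimethylsilyloxy)ethyl]-4,4-diethoxybut-2-en-1-yl acetate | CC(C)(C)[Si](C)(C)OCC/C(COC(C)=O)=C/C(OCC)OCC | intermediate
10 | (2Z)-4,4-diethoxy-2-(2-hydroxyethyl)but-2-en-1-yl acetate | OCC/C(COC(C)=O)=C/C(OCC)OCC | intermediate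
11 | (2Z)-4,4-diethoxy-2-(2-oxoethyl)but-2-en-1-yl acetate | O=CC/C(COC(C)=O)=C/C(OCC)OCC | intermediate
12 | (2R)-2-{[(4-methoxybenzyl)oxy]methyl}oxirane | C1[C@@H](O1)COCc2ccc(OC)cc2 | starting material
13 | (2R)-1-[(4-methoxybenzyl)oxy]pent-4-yn-2-ol | C#CC[C@@H](O)COCc1ccc(OC)cc1 | intermediate
14 | (Z)-alkenyl(dimethyl)alane of 13 as its O-dimethylaluminium alkoxide, Al cis to the CH2 chain (not isolated) | C[Al](C)/C=C(/C)C[C@@H](O[Al](C)C)COCc1ccc(OC)cc1 | intermediate
15 | (2R,4Z)-5-iodo-1-[(4-methoxybenzyl)oxy]-4-methylpent-4-en-2-ol | I/C=C(/C)C[C@@H](O)COCc1ccc(OC)cc1 | intermediate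
16 | tert-butyl({(2R,4Z)-5-iodo-1-[(4-methoxybenzyl)oxy]-4-methylpent-4-en-2-yl}oxy)dimethylsilane | I/C=C(/C)C[C@@H](O[Si](C)(C)C(C)(C)C)COCc1ccc(OC)cc1 | intermediate
17 | (2R,4Z)-2-[(tert-butyldimethylsilyl)oxy]-5-iodo-4-methylpent-4-en-1-ol | I/C=C(/C)C[C@@H](O[Si](C)(C)C(C)(C)C)CO | intermediate
18 | (2R,4Z)-2-[(tert-butyldimethylsilyl)oxy]-5-iodo-4-methylpent-4-enal | I/C=C(/C)C[C@@H](O[Si](C)(C)C(C)(C)C)C=O | intermediate
19 | methyl acrylate | C=CC(=O)OC | starting material
20 | methyl (4R,6Z)-4-[(tert-butyldimethylsilyl)oxy]-3-hydroxy-7-iodo-6-methyl-2-methylidenehept-6-enoate, C3 epimer mixture | I/C=C(/C)C[C@@H](O[Si](C)(C)C(C)(C)C)C(O)C(=C)C(=O)OC | intermediate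
21 | methyl (4R,6Z)-4-[(tert-butyldimethylsilyl)oxy]-7-iodo-6-methyl-2-methylidene-3-[(triethylsilyl)oxy]hept-6-enoate, C3 epimer mixture | I/C=C(/C)C[C@@H](O[Si](C)(C)C(C)(C)C)C(O[Si](CC)(CC)CC)C(=C)C(=O)OC | intermediate
22 | methyl (4R,6Z,8S,10Z)-10-(acetoxymethyl)-4-[(tert-butyldimethylsilyl)oxy]-12,12-diethoxy-8-hydroxy-6-methyl-2-methylidene-3-[(triethylsilyl)oxy]dodeca-6,10-dienoate, C3 epimer mixture | CCOC(OCC)/C=C(\COC(C)=O)C[C@H](O)/C=C(/C)C[C@@H](O[Si](C)(C)C(C)(C)C)C(O[Si](CC)(CC)CC)C(=C)C(=O)OC | intermediate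
23 | angelic acid, (2Z)-2-methylbut-2-enoic acid | C/C=C(/C)C(=O)O | starting material
24 | (2Z)-2-methylbut-2-enoic 2,4,6-trichlorobenzoic anhydride (not isolated) | C/C=C(/C)C(=O)OC(=O)c1c(Cl)cc(Cl)cc1Cl | intermediate
25 | methyl (4R,6Z,8S,10Z)-10-(acetoxymethyl)-4-[(tert-butyldimethylsilyl)oxy]-12,12-diethoxy-6-methyl-2-methylidene-8-{[(2Z)-2-methylbut-2-enoyl]oxy}-3-[(triethylsilyl)oxy]dodeca-6,10-dienoate, C3 epimer mixture | CCOC(OCC)/C=C(\COC(C)=O)C[C@H](OC(=O)/C(C)=C\C)/C=C(/C)C[C@@H](O[Si](C)(C)C(C)(C)C)C(O[Si](CC)(CC)CC)C(=C)C(=O)OC | intermediate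
26 | methyl (4R,6Z,8S,10Z)-10-(acetoxymethyl)-4-[(tert-butyldimethylsilyl)oxy]-3-hydroxy-6-methyl-2-methylidene-8-{[(2Z)-2-methylbut-2-enoyl]oxy}-12-oxododeca-6,10-dienoate, C3 epimer mixture | O=C/C=C(\COC(C)=O)C[C@H](OC(=O)/C(C)=C\C)/C=C(/C)C[C@@H](O[Si](C)(C)C(C)(C)C)C(O)C(=C)C(=O)OC | intermediate
27 | methyl (2Z,4R,6Z,8S,10Z)-10-(acetoxymethyl)-2-(bromomethyl)-4-[(tert-butyldimethylsilyl)oxy]-6-methyl-8-{[(2Z)-2-methylbut-2-enoyl]oxy}-12-oxododeca-2,6,10-trienoate | O=C/C=C(\COC(C)=O)C[C@H](OC(=O)/C(C)=C\C)/C=C(/C)C[C@@H](O[Si](C)(C)C(C)(C)C)/C=C(\CBr)C(=O)OC | intermediate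
28 | methyl 2-[(1S,2R,3Z,6S,7Z,10R)-4-(acetoxymethyl)-10-[(tert-butyldimethylsilyl)oxy]-2-hydroxy-8-methyl-6-{[(2Z)-2-methylbut-2-enoyl]oxy}cyclodeca-3,7-dien-1-yl]prop-2-enoate (not isolated) | C=C(C(=O)OC)[C@H]1[C@H](O)/C=C(\COC(C)=O)C[C@H](OC(=O)/C(C)=C\C)/C=C(/C)C[C@H]1O[Si](C)(C)C(C)(C)C | intermediate
29 | [(3aS,4R,6Z,8S,10Z,11aR)-4-[(tert-butyldimethylsilyl)oxy]-6-methyl-3-methylidene-8-{[(2Z)-2-methylbut-2-enoyl]oxy}-2-oxo-2,3,3a,4,5,8,9,11a-octahydrocyclodeca[b]furan-10-yl]methyl acetate (same spatial arrangement as 30; the 3a descriptor changes only through CIP priority) | C=C1C(=O)O[C@@H]2/C=C(\COC(C)=O)C[C@H](OC(=O)/C(C)=C\C)/C=C(/C)C[C@@H](O[Si](C)(C)C(C)(C)C)[C@@H]12 | intermediate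
30 | [(3aR,4R,6Z,8S,10Z,11aR)-4-hydroxy-6-methyl-3-methylidene-8-{[(2Z)-2-methylbut-2-enoyl]oxy}-2-oxo-2,3,3a,4,5,8,9,11a-octahydrocyclodeca[b]furan-10-yl]methyl acetate | C=C1C(=O)O[C@@H]2/C=C(\COC(C)=O)C[C@H](OC(=O)/C(C)=C\C)/C=C(/C)C[C@@H](O)[C@@H]12 | target

**Totals**
Total step count: 20.
Longest linear sequence: 13 steps (1–7 then 15–20; the branch 8–14 then 15–20 is equally long).

**Three steps most likely to fail**

Step 19 (macrocyclisation). The ring may close poorly, or the C6/C7 pair may form with the wrong sense relative to C8; the facial outcome is a model-based expectation, not a precedent for this substitution pattern. Fallback: starting from 26, convert the Baylis–Hillman alcohol into the methyl carbonate of 26 F3 (ClCO2Me, pyridine, CH2Cl2, 0 °C) and close the ring by Pd(0)-catalysed umpolung allylation (Pd(PPh3)4 cat., Et2Zn, THF, high dilution). The π-allylpalladium formed from the activated carbonate is transmetalated to an allylzinc, which adds to the aldehyde through a closed transition state with its own diastereoselectivity. This comes back to the route at hydroxy ester 28, which lactonises to 29 as in step 19.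

Step 15 (fragment union). The β,γ-unsaturated aldehyde 11 is labile and the ligand-controlled selectivity at C2 may be low. Fallback: starting from 11 and 21, run the Ni/Cr coupling without chiral ligand (CrCl2, NiCl2 cat., DMSO, rt) to obtain the carbinol-epimer mixture F1. Oxidise it with Dess–Martin periodinane to the (Z)-enone F2. Reduce F2 with (R)-Me-CBS/catecholborane (toluene, −78 °C), where the alkenyl arm acts as the large group and the 2S alcohol results. This comes back to the route at 22.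

Step 13 (Baylis–Hillman). The reaction is slow, and several days with DABCO could erode the α-silyloxy stereocentre. Fallback: starting from 18, use vinylalumination in place of amine catalysis: methyl propiolate is hydroaluminated with DIBAL-H/NMO (THF, 0 °C) to the [1-(methoxycarbonyl)vinyl]alane, which adds to 18 within hours without base. This comes back to the route directly at 20 and makes no new isolated compound.

**Further compounds**
F1 | step 15 | methyl (4R,6Z,10Z)-10-(acetoxymethyl)-4-[(tert-butyldimethylsilyl)oxy]-12,12-diethoxy-8-hydroxy-6-methyl-2-methylidene-3-[(triethylsilyl)oxy]dodeca-6,10-dienoate, both C8 epimers | CCOC(OCC)/C=C(\COC(C)=O)CC(O)/C=C(/C)C[C@@H](O[Si](C)(C)C(C)(C)C)C(O[Si](CC)(CC)CC)C(=C)C(=O)OC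
F2 | step 15 | methyl (4R,6Z,10Z)-10-(acetoxymethyl)-4-[(tert-butyldimethylsilyl)oxy]-12,12-diethoxy-6-methyl-2-methylidene-8-oxo-3-[(triethylsilyl)oxy]dodeca-6,10-dienoate | CCOC(OCC)/C=C(\COC(C)=O)CC(=O)/C=C(/C)C[C@@H](O[Si](C)(C)C(C)(C)C)C(O[Si](CC)(CC)CC)C(=C)C(=O)OC
F3 | step 19 | methyl (4R,6Z,8S,10Z)-10-(acetoxymethyl)-4-[(tert-butyldimethylsilyl)oxy]-3-[(methoxycarbonyl)oxy]-6-methyl-2-methylidene-8-{[(2Z)-2-methylbut-2-enoyl]oxy}-12-oxododeca-6,10-dienoate | O=C/C=C(\COC(C)=O)C[C@H](OC(=O)/C(C)=C\C)/C=C(/C)C[C@@H](O[Si](C)(C)C(C)(C)C)C(OC(=O)OC)C(=C)C(=O)OC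
F0 | step 13 | none | none
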